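**Assumption:** the target has no stereocentre, so the "single enantiomer" requirement is met automatically. The only stereo-elements on the route are the (E)-enone of 5, the racemic transient centre of 6 and the (Z)-exocyclic alkene of 9; none survives into 10.

## Retrosynthetic overview

1. The 2,2-dimethylpyran ring is made last, directly on the unprotected trihydroxyisoflavone 7 with prenal 8: condensation at C2', then o-quinone methide 9, then oxa-6π closure (the ring closure presumed for prenyl-derived chromenes).
2. Isoflavone 7 comes from 2'-hydroxychalcone 5 by an isoflavone-synthase-type oxidative 1,2-aryl shift, then closure of the 2'-OH onto the acetal carbon; all MOM groups fall in the same pot.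
3. Chalcone 5 comes from a Claisen–Schmidt condensation of ketone 2 (from 2,4-dihydroxyacetophenone 1) with aldehyde 4 (from 5-hydroxyvanillin 3).
4. Ring order: A and B rings are bought; the pyranone C ring forms in step 4; the dimethylpyran ring forms in step 5.

## Route

**Step 1**
Reactants: 1 2,4-dihydroxyacetophenone
Product: 2 1-[2-hydroxy-4-(methoxymethoxy)phenyl]ethan-1-one
Conditions: MOMCl (1.1 equiv), K2CO3 (2 equiv), acetone, 0 °C → rt
Reagents that add atoms: chloromethyl methyl ether (MOMCl), COCCl
Why: Williamson-type O-alkylation that is selective for the 4-OH, because the 2-OH is locked in a hydrogen bond to the ketone and is not ionised by K2CO3 in acetone.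

**Step 2**
Reactants: 3 3,4-dihydroxy-5-methoxybenzaldehyde (5-hydroxyvanillin)
Product: 4 3-methoxy-4,5-bis(methoxymethoxy)benzaldehyde
Conditions: MOMCl (2.6 equiv), K2CO3 (4 equiv), acetone, reflux
Reagents that add atoms: chloromethyl methyl ether (MOMCl), COCCl
Why: exhaustive Williamson-type O-alkylation of both catechol hydroxyls, which masks the oxidation-sensitive catechol for the base and Tl(III) steps with a group that the acid stage of step 4 removes for free.

**Step 3**
Reactants: 2 1-[2-hydroxy-4-(methoxymethoxy)phenyl]ethan-1-one; 4 3-methoxy-4,5-bis(methoxymethoxy)benzaldehyde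
Product: 5 (E)-1-[2-hydroxy-4-(methoxymethoxy)phenyl]-3-[3-methoxy-4,5-bis(methoxymethoxy)phenyl]prop-2-en-1-one
Conditions: KOH (50% aq, 15 equiv), EtOH, rt, 36 h; cold 1 M HCl to pH 5–6
Reagents that add atoms: none
Why: Claisen–Schmidt aldol condensation of the methyl ketone enolate with a non-enolisable aldehyde, in which E1cB dehydration gives the thermodynamically favoured (E)-enone and the MOM ethers are inert to hydroxide.

**Step 4**
Reactants: 5 (E)-1-[2-hydroxy-4-(methoxymethoxy)phenyl]-3-[3-methoxy-4,5-bis(methoxymethoxy)phenyl]prop-2-en-1-one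
Product: 7 3-(3,4-dihydroxy-5-methoxyphenyl)-7-hydroxy-4H-chromen-4-one, via dimethyl acetal 6 (not isolated)
Conditions: Tl(NO3)3·3H2O (1.1 equiv), MeOH/HC(OMe)3 1:1, rt, 4 h; NaHSO3 quench, filter off Tl(I) salts; then 10% HCl, MeOH, 60 °C, 3 h
Reagents that add atoms: none
Why: thallium(III)-mediated oxidative 1,2-aryl migration of a 2'-hydroxychalcone (the chemical counterpart of isoflavone synthase), in which oxythallation of the enone, shift of the electron-rich B ring from Cβ to Cα with loss of Tl(I) and methanol capture give acetal 6 (solvent MeOH supplies its two OMe groups, which leave again as MeOH), after which the 2'-OH closes onto the acetal carbon under HCl to form the pyranone ring while the three MOM ethers are transacetalised off; the transient centre of 6 is racemic and is erased on aromatisation to the chromone.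

**Step 5**
Reactants: 7 3-(3,4-dihydroxy-5-methoxyphenyl)-7-hydroxy-4H-chromen-4-one; 8 3-methylbut-2-enal (prenal)
Product: 10 7-hydroxy-3-(8-hydroxy-7-methoxy-2,2-dimethyl-2H-chromen-5-yl)-4H-chromen-4-one, via ortho-quinone methide 9 (not isolated)
Conditions: 8 (1.5 equiv), ethylenediammonium diacetate (20 mol %), degassed 1,4-dioxane, 100 °C, Ar, sealed tube
Reagents that add atoms: 3-methylbut-2-enal (prenal, 8), CC(C)=CC=O
Why: amine-catalysed Knoevenagel-type ortho-C-condensation followed by oxa-6π electrocyclisation (formal [3+3] chromene annulation), in which the iminium of 8 is attacked at C2' (ortho to 3'-OH and para to 5'-OMe, a resorcinol-monoether-type carbon), amine loss gives (Z)-dienone 9 and this closes to the pyran, whereas the 4'-OH has no free ortho carbon, a C6' adduct cannot cyclise and reverts, and the 7-OH/C8 site is a deactivated vinylogous acid that normally needs about 140 °C in pyridine to annulate; no stereocentre is created.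

## Compound list

1 | 1-(2,4-dihydroxyphenyl)ethan-1-one (2,4-dihydroxyacetophenone) | CC(=O)c1ccc(O)cc1O | starting material
2 | 1-[2-hydroxy-4-(methoxymethoxy)phenyl]ethan-1-one | CC(=O)c1ccc(OCOC)cc1O | intermediate
3 | 3,4-dihydroxy-5-methoxybenzaldehyde (5-hydroxyvanillin) | COc1cc(C=O)cc(O)c1O | starting material
4 | 3-methoxy-4,5-bis(methoxymethoxy)benzaldehyde | COCOc1cc(C=O)cc(OC)c1OCOC | intermediate
5 | (E)-1-[2-hydroxy-4-(methoxymethoxy)phenyl]-3-[3-methoxy-4,5-bis(methoxymethoxy)phenyl]prop-2-en-1-one | COCOc1ccc(C(=O)/C=C/c2cc(OC)c(OCOC)c(OCOC)c2)c(O)c1 | intermediate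
6 | 1-[2-hydroxy-4-(methoxymethoxy)phenyl]-3,3-dimethoxy-2-[3-methoxy-4,5-bis(methoxymethoxy)phenyl]propan-1-one (racemic; not isolated) | COCOc1ccc(C(=O)C(C(OC)OC)c2cc(OC)c(OCOC)c(OCOC)c2)c(O)c1 | intermediate
7 | 3-(3,4-dihydroxy-5-methoxyphenyl)-7-hydroxy-4H-chromen-4-one | COc1cc(-c2coc3cc(O)ccc3c2=O)cc(O)c1O | intermediate
8 | 3-methylbut-2-enal (prenal) | CC(C)=CC=O | starting material
9 | 7-hydroxy-3-[(6Z)-4-hydroxy-3-methoxy-6-(3-methylbut-2-en-1-ylidene)-5-oxocyclohexa-1,3-dien-1-yl]-4H-chromen-4-one (o-quinone methide; not isolated) | COC1=C(O)C(=O)/C(=C\C=C(C)C)C(=C1)c1coc2cc(O)ccc2c1=O | intermediate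
10 | 7-hydroxy-3-(8-hydroxy-7-methoxy-2,2-dimethyl-2H-chromen-5-yl)-4H-chromen-4-one | COc1cc(-c2coc3cc(O)ccc3c2=O)c2c(c1O)OC(C)(C)C=C2 | target

## Step count and risks

Total steps: 5 (steps 1 and 2 run in parallel and converge in step 3).
Longest linear sequence: 4 (1 → 2 → 5 → 7 → 10, or 3 → 4 → 5 → 7 → 10).

**Steps most likely to fail**

**Step 5 (site-selective annulation on the free triol).** The risks are competing annulation at C8 of the A ring, sluggish attack at the hindered C2', and air oxidation of the catechol. The fallback sets out from 7 and comes back at 10. The monoanion of 7 (K2CO3, 1.0 equiv, DMF, 0 °C; only the 7-OH, pKa about 7, is ionised) is acylated with pivaloyl chloride to give 3-(3,4-dihydroxy-5-methoxyphenyl)-4-oxo-4H-chromen-7-yl pivalate F1. With the A ring blocked and deactivated, the annulation with 8 can be forced (pyridine, 130 °C) to give 3-(8-hydroxy-7-methoxy-2,2-dimethyl-2H-chromen-5-yl)-4-oxo-4H-chromen-7-yl pivalate F2. Methanolysis (K2CO3, MeOH, rt) then removes the ester and returns to 10.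

**Step 4 (oxidative aryl shift).** The 3,4,5-trioxygenated B ring is a weaker migrating group than a simple 4-alkoxyphenyl, so aurone formation may compete, and the HNO3 released may strip MOM groups early and expose phenols to Tl(III). The fallback sets out from 5 and comes back at 7, following the biosynthetic order chalcone → flavanone → isoflavone. Chalcone 5 is cyclised by oxa-Michael addition (NaOAc, EtOH, reflux) to racemic 7-(methoxymethoxy)-2-[3-methoxy-4,5-bis(methoxymethoxy)phenyl]chroman-4-one F3. The 2,3-aryl shift with dehydrogenation is then done with [hydroxy(tosyloxy)iodo]benzene in MeCN at 60 °C to give 7-(methoxymethoxy)-3-[3-methoxy-4,5-bis(methoxymethoxy)phenyl]-4H-chromen-4-one F4. HCl in MeOH removes the three MOM groups and returns to 7.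

**Step 3 (Claisen–Schmidt condensation).** The electron-rich, di-ortho-flanked aldehyde reacts slowly with the phenoxide-deactivated ketone, and flavanone formation or MOM loss can occur on acidification. The fallback sets out from 1 (with 3) and comes back at 5. Unprotected 1 and 3 are condensed under Lewis acid (BF3·OEt2, 1,4-dioxane, rt; the boron chelate of the o-hydroxyacetophenone serves as the enol component) to give (E)-1-(2,4-dihydroxyphenyl)-3-(3,4-dihydroxy-5-methoxyphenyl)prop-2-en-1-one F5. Treatment with MOMCl (3.3 equiv) and K2CO3 in acetone then protects the three non-chelated hydroxyls and leaves the hydrogen-bonded 2'-OH free, returning to 5.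

## Further compounds

F1 | step 5 | 3-(3,4-dihydroxy-5-methoxyphenyl)-4-oxo-4H-chromen-7-yl pivalate | COc1cc(-c2coc3cc(OC(=O)C(C)(C)C)ccc3c2=O)cc(O)c1O
F2 | step 5 | 3-(8-hydroxy-7-methoxy-2,2-dimethyl-2H-chromen-5-yl)-4-oxo-4H-chromen-7-yl pivalate | COc1cc(-c2coc3cc(OC(=O)C(C)(C)C)ccc3c2=O)c2c(c1O)OC(C)(C)C=C2
F3 | step 4 | 7-(methoxymethoxy)-2-[3-methoxy-4,5-bis(methoxymethoxy)phenyl]chroman-4-one (racemic) | COCOc1ccc2C(=O)CC(Oc2c1)c1cc(OC)c(OCOC)c(OCOC)c1
F4 | step 4 | 7-(methoxymethoxy)-3-[3-methoxy-4,5-bis(methoxymethoxy)phenyl]-4H-chromen-4-one | COCOc1ccc2c(c1)occ(-c1cc(OC)c(OCOC)c(OCOC)c1)c2=O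
F5 | step 3 | (E)-1-(2,4-dihydroxyphenyl)-3-(3,4-dihydroxy-5-methoxyphenyl)prop-2-en-1-one | COc1cc(/C=C/C(=O)c2ccc(O)cc2O)cc(O)c1O
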